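Retrosynthesis: the O8 benzyl ether and the O5/O7 methyl ethers are removed first; ring A is then cut at C6–C7 and C7–C8, which takes C7 out as a carbonate carbon and leaves a 2-pyranone (ring B) carrying an acetyl group (C5 and C6) and a CH2OBn group (C8).
This cut is possible because ring A is a resorcinol unit with oxygen on C5 and C7, hydrogen on C6 and the extra oxygen on C8: C7 is at the carbonic acid level and C6 and C8 are enolisable carbons on either side of it.
Ring B is cut at C4–C4a and O1–C2 into an arylpropiolate and a β-keto ester whose ester carbon later becomes the acetyl carbonyl (C5).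
Forward: ring B is made first by Michael addition–lactonisation, the ester is turned into the methyl ketone, ring A is closed by the double acylation, and methylation and debenzylation finish the synthesis.
The target has no stereocentre; the alkene geometry of the Michael adduct equilibrates and disappears in the pyranone, so no stereocontrol is needed.

Key step: step 6

Remark: ring A atoms are named with the coumarin numbering (C5 to C8) even while they are still part of the pyranone precursors.

Step 1
Reactants: 1 4-ethynyl-1,2-dimethoxybenzene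
Product: 3 methyl 3-(3,4-dimethoxyphenyl)prop-2-ynoate, via lithium acetylide 2 (not isolated)
Conditions: n-BuLi, THF, −78 °C; then ClCO2Me, −78 to 0 °C
Reagents that add atoms: n-butyllithium, [Li]CCCC (lithium of 2 only); methyl chloroformate, COC(=O)Cl
Why: Deprotonation of the terminal alkyne and C-acylation of the lithium acetylide with a chloroformate is the standard alkynoate synthesis, and the aryl methyl ethers do not cause competing ring lithiation at −78 °C.

Step 2
Reactants: 4 tert-butyl acetate, 5 benzyloxyacetyl chloride
Product: 7 tert-butyl 4-(benzyloxy)-3-oxobutanoate, via lithium enolate 6 (not isolated)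
Conditions: LiN(iPr)2 (2.1 equiv), 4 (2.1 equiv), THF, −78 °C; then 5 (1 equiv), −78 °C; aq. NH4Cl
Reagents that add atoms: lithium diisopropylamide, [Li]N(C(C)C)C(C)C (lithium of 6 only)
Why: Crossed Claisen condensation of a preformed ester enolate with an acid chloride, in which the second equivalent of enolate deprotonates the β-keto ester as it forms and so prevents double acylation.

Step 3
Reactants: 3 methyl 3-(3,4-dimethoxyphenyl)prop-2-ynoate, 7 tert-butyl 4-(benzyloxy)-3-oxobutanoate
Product: 9 tert-butyl 6-[(benzyloxy)methyl]-4-(3,4-dimethoxyphenyl)-2-oxo-2H-pyran-5-carboxylate, via Michael adduct 8 (not isolated)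
Conditions: Cs2CO3 (0.3 equiv), DMF, 60 °C
Reagents that add atoms: none
Why: Tandem Michael addition–enol lactonisation of a β-keto ester with an alkynoate, a classical 2-pyranone synthesis: the doubly activated carbon of 7 adds to the aryl-bearing alkyne carbon of 3, the E and Z forms of adduct 8 interconvert through the dienolate, and the only ketone enol oxygen closes on the methyl ester, so that O1 can only end up on the carbon carrying CH2OBn.

Step 4
Reactants: 9 tert-butyl 6-[(benzyloxy)methyl]-4-(3,4-dimethoxyphenyl)-2-oxo-2H-pyran-5-carboxylate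
Product: 10 6-[(benzyloxy)methyl]-4-(3,4-dimethoxyphenyl)-2-oxo-2H-pyran-5-carboxylic acid
Conditions: CF3CO2H, CH2Cl2, 0 °C to rt
Reagents that add atoms: none
Why: Acidolysis of a tert-butyl ester by the E1 pathway (loss of 2-methylpropene), to which the benzyl ether, the aryl methyl ethers and the acid-stable 2-pyranone are inert.

Step 5
Reactants: 10 6-[(benzyloxy)methyl]-4-(3,4-dimethoxyphenyl)-2-oxo-2H-pyran-5-carboxylic acid
Product: 12 5-acetyl-6-[(benzyloxy)methyl]-4-(3,4-dimethoxyphenyl)-2H-pyran-2-one, via acid chloride 11 (not isolated)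
Conditions: (COCl)2, cat. DMF, CH2Cl2, 0 °C to rt, evaporate; then Me2CuLi (from MeLi and CuI), Et2O/THF, −78 °C
Reagents that add atoms: oxalyl chloride, O=C(Cl)C(=O)Cl (chlorine of 11 only); lithium dimethylcuprate, [Li+].C[Cu-]C (made in the flask from methyllithium, [Li]C, and CuI)
Why: Acid chloride formation under Vilsmeier-type catalysis and acyl substitution by a lithium dialkylcuprate, which at −78 °C reacts with acid chlorides much faster than with lactones, enoates or the ketone formed and is too weakly basic to deprotonate the CH2OBn group.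

Step 6
Reactants: 12 5-acetyl-6-[(benzyloxy)methyl]-4-(3,4-dimethoxyphenyl)-2H-pyran-2-one, 13 dimethyl carbonate
Product: 15 8-(benzyloxy)-4-(3,4-dimethoxyphenyl)-5,7-dihydroxy-2H-chromen-2-one, via β-keto ester 14 (not isolated)
Conditions: LiN(SiMe3)2 (3.5 equiv), THF, −78 °C; then 13 (1.1 equiv), −78 °C to reflux; aq. HCl
Reagents that add atoms: none
Why: Proposed new method: excess LiN(SiMe3)2 converts 12 into its delocalised anion, the acetyl enolate carbon (C6) is acylated by dimethyl carbonate in a Claisen condensation to give β-keto ester 14, and the vinylogous carbanion at the CH2OBn carbon (C8), conjugated through the pyranone with both the ketone and the lactone carbonyl, then attacks the new ester and expels methoxide, after which double enolisation of the cyclohexane-1,3-dione gives aromatic ring A. The closest known reactions are the Claisen acylation of methyl ketones with dialkyl carbonates, the one-pot conversion of 2-hydroxyacetophenones into 4-hydroxycoumarins with a dialkyl carbonate and base, the acylation of 6-methyl-2-pyranone anions at the methyl carbon, and Dieckmann-type closures of 3,5-dioxo esters to resorcinols. Ring A closes in a 6-exo-trig Dieckmann mode whichever of the two carbons is acylated first, and no stereocentre is formed. The step needs site selectivity and survival of the lactone: only the acetyl methyl and the CH2OBn carbon carry acidic hydrogens and a one-carbon electrophile can bridge them only into a six-membered ring, so O1 and the benzyloxy-bearing C8 are fixed by the preformed ring B, while the non-nucleophilic amide base, the anionic state of substrate and intermediates and the use of a single equivalent of the sluggish carbonate should suppress lactone opening and a second intermolecular acylation. Aromatisation to the phloroglucinol-type dianion should make the closure irreversible.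

Step 7
Reactants: 15 8-(benzyloxy)-4-(3,4-dimethoxyphenyl)-5,7-dihydroxy-2H-chromen-2-one
Product: 16 8-(benzyloxy)-4-(3,4-dimethoxyphenyl)-5,7-dimethoxy-2H-chromen-2-one
Conditions: Me2SO4, K2CO3, acetone, reflux
Reagents that add atoms: dimethyl sulfate, COS(=O)(=O)OC
Why: Williamson-type O-methylation of the two phenoxides, routine for 5,7-dihydroxycoumarins, under carbonate conditions that leave the lactone and the benzyl ether intact.

Step 8
Reactants: 16 8-(benzyloxy)-4-(3,4-dimethoxyphenyl)-5,7-dimethoxy-2H-chromen-2-one
Product: 17 4-(3,4-dimethoxyphenyl)-8-hydroxy-5,7-dimethoxy-2H-chromen-2-one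
Conditions: H2 (1 atm), 10% Pd/C, EtOAc/MeOH, rt
Reagents that add atoms: none
Why: Catalytic hydrogenolysis of the benzyl ether, which at atmospheric pressure is faster than saturation of the trisubstituted, aryl-conjugated C3=C4 bond of the coumarin and leaves the aryl methyl ethers untouched.

Compound list
1 | 4-ethynyl-1,2-dimethoxybenzene | C#Cc1ccc(OC)c(OC)c1 | starting material
2 | lithium (3,4-dimethoxyphenyl)acetylide (not isolated) | [Li+].[C-]#Cc1ccc(OC)c(OC)c1 | intermediate
3 | methyl 3-(3,4-dimethoxyphenyl)prop-2-ynoate | COC(=O)C#Cc1ccc(OC)c(OC)c1 | intermediate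
4 | tert-butyl acetate | CC(=O)OC(C)(C)C | starting material
5 | benzyloxyacetyl chloride | O=C(Cl)COCc1ccccc1 | starting material
6 | lithium 1-tert-butoxyethen-1-olate, the lithium enolate of 4 (not isolated) | [Li+].[O-]C(=C)OC(C)(C)C | intermediate
7 | tert-butyl 4-(benzyloxy)-3-oxobutanoate | CC(C)(C)OC(=O)CC(=O)COCc1ccccc1 | intermediate
8 | 1-tert-butyl 5-methyl (3E)-2-[(benzyloxy)acetyl]-3-(3,4-dimethoxyphenyl)pent-3-enedioate (racemic; not isolated) | COC(=O)/C=C(/c1ccc(OC)c(OC)c1)C(C(=O)OC(C)(C)C)C(=O)COCc1ccccc1 | intermediate
9 | tert-butyl 6-[(benzyloxy)methyl]-4-(3,4-dimethoxyphenyl)-2-oxo-2H-pyran-5-carboxylate | CC(C)(C)OC(=O)c1c(COCc2ccccc2)oc(=O)cc1-c1ccc(OC)c(OC)c1 | intermediate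
10 | 6-[(benzyloxy)methyl]-4-(3,4-dimethoxyphenyl)-2-oxo-2H-pyran-5-carboxylic acid | OC(=O)c1c(COCc2ccccc2)oc(=O)cc1-c1ccc(OC)c(OC)c1 | intermediate
11 | 6-[(benzyloxy)methyl]-4-(3,4-dimethoxyphenyl)-2-oxo-2H-pyran-5-carbonyl chloride (not isolated) | O=C(Cl)c1c(COCc2ccccc2)oc(=O)cc1-c1ccc(OC)c(OC)c1 | intermediate
12 | 5-acetyl-6-[(benzyloxy)methyl]-4-(3,4-dimethoxyphenyl)-2H-pyran-2-one | CC(=O)c1c(COCc2ccccc2)oc(=O)cc1-c1ccc(OC)c(OC)c1 | intermediate
13 | dimethyl carbonate | COC(=O)OC | starting material
14 | methyl 3-{6-[(benzyloxy)methyl]-4-(3,4-dimethoxyphenyl)-2-oxo-2H-pyran-5-yl}-3-oxopropanoate (not isolated) | COC(=O)CC(=O)c1c(COCc2ccccc2)oc(=O)cc1-c1ccc(OC)c(OC)c1 | intermediate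
15 | 8-(benzyloxy)-4-(3,4-dimethoxyphenyl)-5,7-dihydroxy-2H-chromen-2-one | COc1ccc(-c2cc(=O)oc3c(OCc4ccccc4)c(O)cc(O)c23)cc1OC | intermediate
16 | 8-(benzyloxy)-4-(3,4-dimethoxyphenyl)-5,7-dimethoxy-2H-chromen-2-one | COc1ccc(-c2cc(=O)oc3c(OCc4ccccc4)c(OC)cc(OC)c23)cc1OC | intermediate
17 | 4-(3,4-dimethoxyphenyl)-8-hydroxy-5,7-dimethoxy-2H-chromen-2-one (8-hydroxy-5,7,3',4'-tetramethoxy-4-phenylcoumarin) | COc1ccc(-c2cc(=O)oc3c(O)c(OC)cc(OC)c23)cc1OC | target

Total step count: 8
Longest linear sequence: 7 steps (step 2, then steps 3 to 8; step 1 is a one-step branch that joins at step 3)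

Steps most likely to fail

Step 6 (Proposed new method). The second, intramolecular acylation may stall because every acidic site is deprotonated and the ester is deactivated as its enolate. Meanwhile the liberated methoxide may open the lactone, or a second carbonate molecule may acylate the other terminus. The fallback uses known chemistry and brings ring A in ready-made instead of building it. It sets out from 3. Dakin oxidation of commercial 2-hydroxy-4,6-dimethoxybenzaldehyde (H2O2, aq. NaOH) should give 3,5-dimethoxybenzene-1,2-diol F1. Hydroarylation of alkynoate 3 by F1 (cat. Pd(OAc)2, CF3CO2H/CH2Cl2, rt) should take place at the only free position ortho to a hydroxyl group. The cis aryl acrylate so formed should lactonise in the same flask, whereas any product of attack para to the hydroxyl group cannot lactonise and is separated. This path comes back to the route at 17.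

Step 5. Addition of the methyl nucleophile to the pyranone (conjugate addition or lactone opening) may compete with acyl substitution, as may loss of HCl from the acid chloride through the acidic CH2OBn position. The fallback replaces the organometallic by a soft carbon nucleophile that can neither add twice nor attack the lactone. It sets out from 11, made as in the first half of step 5. Acylation of Meldrum's acid (pyridine, CH2Cl2, 0 °C) should give 5-{[6-[(benzyloxy)methyl]-4-(3,4-dimethoxyphenyl)-2-oxo-2H-pyran-5-yl](hydroxy)methylidene}-2,2-dimethyl-1,3-dioxane-4,6-dione F2. Heating F2 in aqueous acetic acid should hydrolyse and doubly decarboxylate it to the methyl ketone. This path comes back to the route at 12.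

Step 3. Slow Michael addition to the donor-substituted arylpropiolate may let self-condensation or base-induced decomposition of the β-keto ester take over. The fallback builds the pyranone without the alkynoate and brings in the aryl group last by cross-coupling. It sets out from 7. C-acylation with methyl 3-chloro-3-oxopropanoate (MgCl2, pyridine, CH2Cl2, 0 °C) should give 1-tert-butyl 5-methyl 2-[(benzyloxy)acetyl]-3-oxopentanedioate F3. Enol lactonisation of F3 (DBU, toluene, 80 °C) should give tert-butyl 6-[(benzyloxy)methyl]-4-hydroxy-2-oxo-2H-pyran-5-carboxylate F4. Sulfonylation (TsCl, Et3N, CH2Cl2) should give tert-butyl 6-[(benzyloxy)methyl]-4-{[(4-methylphenyl)sulfonyl]oxy}-2-oxo-2H-pyran-5-carboxylate F5. Suzuki–Miyaura coupling of F5 with (3,4-dimethoxyphenyl)boronic acid (Pd(PPh3)4, K2CO3, THF/H2O, 65 °C) comes back to the route at 9.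

Further compounds
F1 | step 6 | 3,5-dimethoxybenzene-1,2-diol | COc1cc(O)c(O)c(OC)c1
F2 | step 5 | 5-{[6-[(benzyloxy)methyl]-4-(3,4-dimethoxyphenyl)-2-oxo-2H-pyran-5-yl](hydroxy)methylidene}-2,2-dimethyl-1,3-dioxane-4,6-dione | CC1(C)OC(=O)C(=C(O)c2c(COCc3ccccc3)oc(=O)cc2-c2ccc(OC)c(OC)c2)C(=O)O1
F3 | step 3 | 1-tert-butyl 5-methyl 2-[(benzyloxy)acetyl]-3-oxopentanedioate | COC(=O)CC(=O)C(C(=O)OC(C)(C)C)C(=O)COCc1ccccc1
F4 | step 3 | tert-butyl 6-[(benzyloxy)methyl]-4-hydroxy-2-oxo-2H-pyran-5-carboxylate | CC(C)(C)OC(=O)c1c(COCc2ccccc2)oc(=O)cc1O
F5 | step 3 | tert-butyl 6-[(benzyloxy)methyl]-4-{[(4-methylphenyl)sulfonyl]oxy}-2-oxo-2H-pyran-5-carboxylate | CC(C)(C)OC(=O)c1c(COCc2ccccc2)oc(=O)cc1OS(=O)(=O)c1ccc(C)cc1
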